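One question stands for this flask, set here beside the earlier runs:

the same everywhere: partner 0.237 M; free catalyst 0.25 mM
- cedar: substrate 0.25 M; impurity 16 µM; run made earlier
- ash: substrate 0.25 M; impurity 24 µM; run made earlier
- maple: substrate 0.12 M; impurity 32 µM; run made earlier
- flask: substrate 0.25 M; impurity 32 µM

| cedar: time / h | cedar: product / % | ash: time / h | ash: product / % | maple: time / h | maple: product / % |
|---|---|---|---|---|---|
| 1.33 | 0.8 | 0.500 | 0.5 | 1.33 | 0.4 |
| 2.50 | 3.6 | 1.50 | 0.9 | 2.50 | 2.3 |
| 4.00 | 6.6 | 3.00 | 3.9 | 4.00 | 4.9 |
| 5.00 | 8.9 | 4.00 | 5.6 | 5.00 | 7.4 |
| 6.00 | 11.0 | 6.00 | 9.9 | 6.00 | 9.7 |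

(scatter of a reading: 0.5 percentage points)

* apparent order in free catalyst when 20 % of the substrate are converted (percent change of the rate of making product for one percent more free catalyst charged)

- no earlier run changes the charge of free catalyst; that part of a forecast is a guess
- what has left substrate counts as converted, also if it is not yet product

My bench rule says a catalyst comes back after each turnover, and reaching 20 % conversion takes 200 turnovers per free catalyst charged, so I first expect the rate to follow the charge with order one. That rule stops where something acts once and stays taken, and the runs hint at this: at 6.00 h product reads 11.0 % in cedar and 9.9 % in ash, which holds more impurity, a gap of 1.1 percentage points against a scatter of 0.5 points. The border is a ratio, impurity charged over free catalyst charged, the poisoned share 12.8 %. If each impurity takes one free catalyst for good and the rate follows what remains, one percent more charge at the same impurity lands on the remainder, so I commit to an order of 1.15, a guess, as no earlier run changes the catalyst charge. The forecast says “Impurity barely changes the later rate” and gives 0.95, lower than my figure.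

The flask gives 1.1.

    substrate + free catalyst ⇌ free catalyst + open intermediate (K = 0.667, k = 0.0641 M⁻¹ s⁻¹)
    free catalyst + open intermediate ⇌ catalyst intermediate (K = 190 M⁻¹, k = 0.307 M⁻¹ s⁻¹)
    partner + catalyst intermediate → free catalyst + product (k = 0.278 M⁻¹ s⁻¹)
    free catalyst + impurity → spent catalyst (k = 56.5 M⁻¹ s⁻¹)

By 0.600 h the flask holds impurity at 0 % of its charge and spent catalyst at 12.8 % of the catalyst charged, and spent catalyst still stands at 12.8 % after 60.0 h. Meanwhile substrate goes over to open intermediate, its half-life by that forward step alone being 16 h at 6.00 h, and partner turns catalyst intermediate into product, and at that time the flask holds free catalyst, the resting state, at 76.2 %, more than catalyst intermediate at 11.0 %, together the 87.2 % of the catalyst charged that lies outside the poisoned share of 12.8 %, with product at 9.91 %.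

(The earlier runs and the new flask were generated by integration with made-up constants, noise included.)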